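## The problem

Atoms are numbered as in germacranolides: ring carbons C1–C10, lactone carbons C11–C13 (C12 the carbonyl), C14 on C10, C15 on C4.

Target 34 is a cyclodeca-1(10),4-diene with a trans-fused α-methylene-γ-butyrolactone across C6 and C7 (O–C6, C7–C11(=C13)–C12). C8 carries an (S)-2-methylbutanoate, C10 a formyl group (C14) and C4 a hydroxymethyl group (C15). Both trisubstituted ring alkenes are ring-cis (C2 and C9 on the same side of C1=C10, C3 and C6 on the same side of C4=C5). Neither geometry can be repaired once the medium ring exists, so each must come from a stereospecific reaction on an open chain. The ring has three contiguous stereocenters, C6, C7 and C8 (all R in 34). C7 and C8 are anti along the C6–C9 chain and can be set together in an acyclic aldol; their 1,2- and 1,3-induction on a C6 carbonyl then points to the C6 configuration of the trans lactone, so C6 can be left to the ring-forming step. The fourth stereocenter lies α to the side-chain ester carbonyl, is bought, and must not meet strong base. A ten-membered ring is costly to close, so the closure must be irreversible and run at high dilution on a chain already folded by the two cis alkenes. The α-methylene lactone and the enal are Michael acceptors, the C8 acyloxy group is placed for vinylogous β-elimination from the enal, and the C15 alcohol is allylic; all must be unveiled late under neutral or mildly acidic conditions. The enabling feature is that C6 is both the allylic carbon next to alkene carbon C5 and the carbinol carbon four atoms from C12 (C6–C7–C11–C12). Addition of a C5 alkenyl metal to a C6 aldehyde therefore makes the ring bond C5–C6 and an alkoxide placed 5-exo to a C12 ester, so one operation can close both rings.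

## Retrosynthesis

**From 34 to lactone 25 (no skeletal bond cut).** The free C15 alcohol is released last from silyl ether 33. The enal is made just before by MnO2 oxidation of allylic alcohol 32, which comes from PMB ether 31. The C8 ester is attached to alcohol 29 with acid 30 only after the methylene group is in place, because the methylenation uses a lithium amide that would enolise the 2-methylbutanoate. The methylene lactone 28 comes from amine 26 through ammonium salt 27, and 26 from the saturated lactone 25. The methylene cannot be carried through the ring closure, since an acrylate next to a C6 aldehyde would be a β,γ-unsaturated aldehyde that drifts into conjugation. This fixes three orthogonal ethers in 25: TES on O8, PMB on O14, TBDPS on O15.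

**25 to aldehyde 23 (C5–C6 and O6–C12 cut).** Neighbouring cuts are weaker: ring-closing metathesis at C4=C5 or C1=C10 gives no control of a trisubstituted geometry in a ten-membered ring, and closure at C6–C7 or C7–C8 would create two stereocenters in the macrocyclic step. The chosen cut creates only C6, next to two centers that direct it, and forms the lactone for free. Precursor 23 is an open chain with two stereocenters, two preformed cis alkenes, an alkenyl iodide, an aldehyde and a methyl ester. The forward step must add an alkenyl metal to the aldehyde but not to the ester, keep the alkene geometry, and favour ring closure over oligomerisation.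

**23 to imide 19 and aldehyde 16 (C7–C8 cut).** The C6 aldehyde of 23 is traced through thioester 22 and silyl ether 21 to aldol adduct 20, and 20 is cut at C7–C8. Cutting C7–C11 instead would mean alkylating a β-silyloxy enolate, which eliminates; cutting C8–C9 would need an allyl metal that reacts at the wrong terminus. The aldol must be anti and under auxiliary control, and the adduct must be silylated before its C8 hydroxyl lactonises onto C12. C6 goes to the aldehyde through a thioester because a C6 alcohol would lactonise onto C12 at the wrong oxidation level.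

**16 to aldehyde 8 and phosphonate 11 (C1=C10 cut).** Aldehyde 16 comes from alcohol 15, silyl ether 14, allylic alcohol 13 and enoate 12, which is cut at C1=C10 by olefination. A Claisen rearrangement would place C2 trans to C9, and a Wittig reaction on a C10 ketone is not selective. The olefination must put the ester trans to C2. Reduction of the C14 ester is done before any other carbonyl is in the molecule, which is why the olefination precedes the aldol.

**8 to alkyne 2 and bromide 3 (C3–C4 and C5–I cut).** Aldehyde 8 comes from acetal 7, which is cut at C3–C4 and C5–I by syn carbocupration of 2 with the copper reagent from 3, then iodination. Hydroxyl-directed anti carbomagnesiation of 1 would put iodine cis to the CH2O group, the wrong isomer, and zirconium-catalysed carboalumination delivers only methyl. The addition must place the alkyl group on the internal carbon, and copper and alkyl must stay cis.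

**Remaining pieces.** Phosphonate 11 is the alkylation product of 9 with 10, imide 19 the acylation product of 17 with 18, and 2 the silyl ether of 1.

## Roads not taken

**Alternative 1:** The cut is made inside a bicycle. C14 is bonded to C4 as well as to C10, so C1–C10 plus C14 form a bicyclo[5.3.1]undecene, and the ten-membered ring is released by Grob fragmentation. KOt-Bu would deprotonate a C14 carbinol, the C4–C14 bond would break as a mesylate leaves C5, and cyclodecadienal A1 would appear with the formyl group and the C4=C5 bond formed together.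
- Merits: ring strain is paid by a fragmentation that needs no dilution, the C4=C5 geometry follows from the antiperiplanar arrangement of the breaking bonds, and C14 arrives at the aldehyde level. In certainty of forming the medium ring this road is better than the chosen one.
- Weak points: in the bicycle the C1=C10 alkene lies in the six-membered ring of C1, C2, C3, C4, C14 and C10, so C2 and C14 are cis. A1 therefore has C2 and C9 on opposite sides, whereas 34 needs them on the same side, and a strained dienal would have to be isomerised. The bicycle (bridgehead alkene, quaternary C4, five stereocenters) is a longer problem than an open chain. A1 also reaches the enal before the lactone exists, so C12 must still be oxidised and C6 lactonised beside a sensitive aldehyde.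
- Comparison: the chosen plan sets against the safer ring formation a short convergent chain assembly, both alkene geometries fixed before closure, and the lactone formed in the ring-closing step.

**Alternative 2:** The cut is the sp2–sp3 bond C1–C2. 9-BBN would hydroborate the terminal C2=C3 alkene of a diene at C4, and the alkylborane would couple with a C1 enol triflate under zerovalent palladium (Pd(PPh3)4, K3PO4) to give lactone ester A2.
- Merits: the lactone and C6, C7 and C8 are all in place before cyclisation, so ring closure creates no stereocenter. This is better than the chosen plan, where C6 is decided in the macrocyclic transition state.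
- Weak points: the triflate must be the isomer with the leaving group trans to the ester, and enolates of α-formyl esters are triflated mainly on the chelated, cis side. Ten-membered rings are at the unfavourable end for B-alkyl Suzuki closure, where protodeboronation and β-hydride elimination compete. A2 carries C14 as a methyl ester, which cannot be reduced to the aldehyde beside the more electrophilic γ-lactone.
- Comparison: the chosen plan answers with an aldehyde whose C7 and C8 centers reinforce each other in directing C6, with a corrective inversion in reserve, and keeps C14 at the alcohol level so that only MnO2 is needed at the end.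

**Alternative 3:** The cut is C7–C8. CrCl2 (divalent chromium) would convert a 3-(bromomethyl)butenolide into an allylchromium species that attacks a tethered C8 aldehyde through its γ-carbon C7, closing the ring, restoring the C11=C13 methylene and giving hydroxy lactone A3.
- Merits: A3 is the same compound as 29 of the chosen route, reached without the aminomethylation, elimination and desilylation steps. In step count after ring closure this road is better.
- Weak points: two stereocenters, C7 and C8, are created in the ring closure under the influence of C6 alone. Attack anti to the C6 substituent should give the trans lactone, but the C8 configuration depends on which aldehyde face the ten-membered transition state presents. The cyclisation substrate is fragile: its C6 hydrogen is allylic and γ to the butenolide carbonyl, and its aldehyde is of the same β,γ-unsaturated type as 16 but must be unveiled last.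
- Comparison: the chosen plan sets against the shorter endgame that C7 and C8 are fixed by an auxiliary on an open chain, and that only C6, biased by both neighbours, is left to the cyclisation.

Key step: step 15

Assumption: 3, 10, 17, 18 and 30 are bought (18 stands for the succinate half-ester otherwise made from succinic anhydride); the C10 center of 11 and the C11 center of 26 and 27 form as mixtures and are destroyed in the following step.

## Steps

Step 1
Reactants: 1 prop-2-yn-1-ol (propargyl alcohol)
Product: 2 tert-butyl(diphenyl)(prop-2-yn-1-yloxy)silane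
Conditions: t-BuPh2SiCl, imidazole, CH2Cl2, 0 °C to rt
Reagents that add atoms: tert-butyl(chloro)diphenylsilane, CC(C)(C)[Si](Cl)(c1ccccc1)c1ccccc1
Why: Standard silylation of a primary alcohol; the bulky, weakly coordinating silyl ether survives to the last step and disfavours oxygen-directed reverse carbometalation in step 2.

Step 2
Reactants: 2 tert-butyl(diphenyl)(prop-2-yn-1-yloxy)silane; 3 2-(2-bromoethyl)-1,3-dioxolane
Product: 7 (E)-tert-butyl{[4-(1,3-dioxolan-2-yl)-2-(iodomethylidene)butyl]oxy}diphenylsilane, via Grignard reagent 4 (not isolated), via alkylcopper reagent 5 (not isolated), via alkenylcopper 6 (not isolated)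
Conditions: 3, Mg, THF, 25 °C; CuBr·SMe2, THF–Me2S, −45 °C; 2, −45 to −15 °C; I2, −45 to 0 °C
Reagents that add atoms: iodine, [I][I]
Why: Normant carbocupration: the alkylcopper adds syn across the terminal alkyne with the alkyl group on the internal carbon C4 and copper on C5, and iodinolysis proceeds with retention, so iodine ends cis to the C3 chain and trans to CH2OSi (the ring-cis C4=C5 geometry). THF and the non-chelating silyl ether are chosen to suppress the reverse regiochemistry that leads to an allene.

Step 3
Reactants: 7 (E)-tert-butyl{[4-(1,3-dioxolan-2-yl)-2-(iodomethylidene)butyl]oxy}diphenylsilane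
Product: 8 (E)-4-{[(tert-butyldiphenylsilyl)oxy]methyl}-5-iodopent-4-enal
Conditions: 2 M HCl, THF, rt
Reagents that add atoms: water, O
Why: Acid-catalysed acetal hydrolysis; the primary TBDPS ether and the alkenyl iodide are stable to dilute aqueous acid at room temperature.

Step 4
Reactants: 9 triethyl phosphonoacetate; 10 (2-bromoethoxy)(tert-butyl)dimethylsilane
Product: 11 ethyl 4-[(tert-butyldimethylsilyl)oxy]-2-(diethoxyphosphoryl)butanoate (racemic)
Conditions: NaH, DMF, 0 °C; 10, NaI (cat.), 60 °C
Reagents that add atoms: none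
Why: C-alkylation of the sodium salt of a phosphonoacetate with a primary bromide; the new center at C10 is racemic and is removed in step 5.

Step 5
Reactants: 11 ethyl 4-[(tert-butyldimethylsilyl)oxy]-2-(diethoxyphosphoryl)butanoate; 8 (E)-4-{[(tert-butyldiphenylsilyl)oxy]methyl}-5-iodopent-4-enal
Product: 12 ethyl (2E,6E)-2-{2-[(tert-butyldimethylsilyl)oxy]ethyl}-6-{[(tert-butyldiphenylsilyl)oxy]methyl}-7-iodohepta-2,6-dienoate
Conditions: LiCl, DBU, MeCN, 0 °C to rt
Reagents that add atoms: none
Why: Horner–Wadsworth–Emmons olefination with LiCl and an amine base; reversible addition and the preference for the ester trans to the β-alkyl chain should give mainly the 2E enoate (C2 cis to C9), the geometry needed for C1=C10. The mild base leaves the alkenyl iodide and silyl ethers untouched.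

Step 6
Reactants: 12 ethyl (2E,6E)-2-{2-[(tert-butyldimethylsilyl)oxy]ethyl}-6-{[(tert-butyldiphenylsilyl)oxy]methyl}-7-iodohepta-2,6-dienoate
Product: 13 (2E,6E)-2-{2-[(tert-butyldimethylsilyl)oxy]ethyl}-6-{[(tert-butyldiphenylsilyl)oxy]methyl}-7-iodohepta-2,6-dien-1-ol
Conditions: i-Bu2AlH, CH2Cl2, −78 to −20 °C; aq. potassium sodium tartrate
Reagents that add atoms: none
Why: 1,2-Reduction of the enoate to the allylic alcohol; it is done here because no other carbonyl group is yet in the molecule.

Step 7
Reactants: 13 (2E,6E)-2-{2-[(tert-butyldimethylsilyl)oxy]ethyl}-6-{[(tert-butyldiphenylsilyl)oxy]methyl}-7-iodohepta-2,6-dien-1-ol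
Product: 14 tert-butyl{[(3E,7E)-8-iodo-3-{[(4-methoxybenzyl)oxy]methyl}-7-{[(tert-butyldiphenylsilyl)oxy]methyl}octa-3,7-dien-1-yl]oxy}dimethylsilane
Conditions: NaH, 4-MeOC6H4CH2Cl, Bu4NI (cat.), THF–DMF, 0 °C to rt
Reagents that add atoms: 4-methoxybenzyl chloride, COc1ccc(CCl)cc1
Why: Williamson etherification; the PMB ether is orthogonal to the three silyl ethers and is the only group removed oxidatively at the end.

Step 8
Reactants: 14 tert-butyl{[(3E,7E)-8-iodo-3-{[(4-methoxybenzyl)oxy]methyl}-7-{[(tert-butyldiphenylsilyl)oxy]methyl}octa-3,7-dien-1-yl]oxy}dimethylsilane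
Product: 15 (3E,7E)-8-iodo-3-{[(4-methoxybenzyl)oxy]methyl}-7-{[(tert-butyldiphenylsilyl)oxy]methyl}octa-3,7-dien-1-ol
Conditions: camphorsulfonic acid (cat.), MeOH–CH2Cl2, 0 °C
Reagents that add atoms: none
Why: Acid-catalysed methanolysis removes the primary TBS ether much faster than the TBDPS ether; the PMB ether is inert.

Step 9
Reactants: 15 (3E,7E)-8-iodo-3-{[(4-methoxybenzyl)oxy]methyl}-7-{[(tert-butyldiphenylsilyl)oxy]methyl}octa-3,7-dien-1-ol
Product: 16 (3E,7E)-8-iodo-3-{[(4-methoxybenzyl)oxy]methyl}-7-{[(tert-butyldiphenylsilyl)oxy]methyl}octa-3,7-dienal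
Conditions: Dess–Martin periodinane, NaHCO3, CH2Cl2, 0 °C to rt
Reagents that add atoms: none
Why: Dess–Martin oxidation under buffered, non-enolising conditions is the standard access to a β,γ-unsaturated aldehyde without migration of the double bond; 16 is used at once.

Step 10
Reactants: 17 (S)-4-benzyl-1,3-oxazolidin-2-one; 18 methyl 4-chloro-4-oxobutanoate
Product: 19 methyl 4-[(4S)-4-benzyl-2-oxo-1,3-oxazolidin-3-yl]-4-oxobutanoate
Conditions: n-BuLi, THF, −78 °C; 18, −78 to 0 °C
Reagents that add atoms: none
Why: N-Acylation of the lithiated oxazolidinone by the acid chloride, which reacts far faster than the methyl ester.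

Step 11
Reactants: 19 methyl 4-[(4S)-4-benzyl-2-oxo-1,3-oxazolidin-3-yl]-4-oxobutanoate; 16 (3E,7E)-8-iodo-3-{[(4-methoxybenzyl)oxy]methyl}-7-{[(tert-butyldiphenylsilyl)oxy]methyl}octa-3,7-dienal
Product: 20 methyl (3R,4R,6E,10E)-3-{[(4S)-4-benzyl-2-oxo-1,3-oxazolidin-3-yl]carbonyl}-4-hydroxy-11-iodo-6-{[(4-methoxybenzyl)oxy]methyl}-10-{[(tert-butyldiphenylsilyl)oxy]methyl}undeca-6,10-dienoate
Conditions: Bu2BOTf, i-Pr2NEt, CH2Cl2, 0 °C; −78 °C, 16 precomplexed with Et2AlCl; then H2O2, MeOH, pH 7 buffer, 0 °C
Reagents that add atoms: none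
Why: Lewis-acid-mediated anti variant of the Evans aldol: the Z boron enolate, chelated to the auxiliary carbonyl because boron is not bound to the aldehyde, attacks the Et2AlCl-activated aldehyde through an open transition state on the face away from the benzyl group. This should set C7 (opposite to the usual syn sense), and the bulky aluminium-complexed carbonyl avoids the enolate substituent, which favours the anti C8 carbinol. Only the imide, not the methyl ester, is enolised.

Step 12
Reactants: 20 methyl (3R,4R,6E,10E)-3-{[(4S)-4-benzyl-2-oxo-1,3-oxazolidin-3-yl]carbonyl}-4-hydroxy-11-iodo-6-{[(4-methoxybenzyl)oxy]methyl}-10-{[(tert-butyldiphenylsilyl)oxy]methyl}undeca-6,10-dienoate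
Product: 21 methyl (3R,4R,6E,10E)-3-{[(4S)-4-benzyl-2-oxo-1,3-oxazolidin-3-yl]carbonyl}-11-iodo-6-{[(4-methoxybenzyl)oxy]methyl}-10-{[(tert-butyldiphenylsilyl)oxy]methyl}-4-[(triethylsilyl)oxy]undeca-6,10-dienoate
Conditions: Et3SiOTf, 2,6-lutidine, CH2Cl2, −78 °C (on crude 20)
Reagents that add atoms: triethylsilyl trifluoromethanesulfonate, CC[Si](CC)(CC)OS(=O)(=O)C(F)(F)F
Why: Silylation by the triflate at −78 °C outruns lactonisation of the γ-hydroxy ester; TES is chosen because it can later be removed beside TBDPS.

Step 13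
Reactants: 21 methyl (3R,4R,6E,10E)-3-{[(4S)-4-benzyl-2-oxo-1,3-oxazolidin-3-yl]carbonyl}-11-iodo-6-{[(4-methoxybenzyl)oxy]methyl}-10-{[(tert-butyldiphenylsilyl)oxy]methyl}-4-[(triethylsilyl)oxy]undeca-6,10-dienoate
Product: 22 methyl (3R,4R,6E,10E)-3-[(ethylsulfanyl)carbonyl]-11-iodo-6-{[(4-methoxybenzyl)oxy]methyl}-10-{[(tert-butyldiphenylsilyl)oxy]methyl}-4-[(triethylsilyl)oxy]undeca-6,10-dienoate
Conditions: EtSH, n-BuLi, THF, −78 to 0 °C
Reagents that add atoms: ethanethiol, CCS
Why: Lithium ethanethiolate cleaves the exocyclic imide carbonyl of hindered aldol adducts by acyl substitution; it is too weakly basic to epimerise C7 or eliminate the silyloxy group, and leaves the methyl ester alone.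

Step 14
Reactants: 22 methyl (3R,4R,6E,10E)-3-[(ethylsulfanyl)carbonyl]-11-iodo-6-{[(4-methoxybenzyl)oxy]methyl}-10-{[(tert-butyldiphenylsilyl)oxy]methyl}-4-[(triethylsilyl)oxy]undeca-6,10-dienoate
Product: 23 methyl (3R,4R,6E,10E)-3-formyl-11-iodo-6-{[(4-methoxybenzyl)oxy]methyl}-10-{[(tert-butyldiphenylsilyl)oxy]methyl}-4-[(triethylsilyl)oxy]undeca-6,10-dienoate
Conditions: i-Bu2AlH (1.1 equiv), CH2Cl2, −78 °C; aq. potassium sodium tartrate
Reagents that add atoms: none
Why: A thioester is reduced at −78 °C to a stable hemithioacetal aluminate much faster than a methyl ester, so one equivalent should give the C6 aldehyde and spare C12; a cold neutral work-up and direct use protect the α-stereocenter.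

Step 15
Reactants: 23 methyl (3R,4R,6E,10E)-3-formyl-11-iodo-6-{[(4-methoxybenzyl)oxy]methyl}-10-{[(tert-butyldiphenylsilyl)oxy]methyl}-4-[(triethylsilyl)oxy]undeca-6,10-dienoate
Product: 25 (6α,7αH,8β)-14-[(4-methoxybenzyl)oxy]-15-[(tert-butyldiphenylsilyl)oxy]-8-[(triethylsilyl)oxy]germacra-1(10),4-dien-12,6-olide (both ring alkenes ring-cis and the lactone trans-fused), via ten-membered hydroxy ester 24 (not isolated)
Conditions: CrCl2 (12 equiv), NiCl2 (1 mol % of Cr), degassed DMSO–THF, slow addition of 23 to 2 mM, rt, then 40 °C; aq. NH4Cl work-up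
Reagents that add atoms: none
Why: CrCl2 reduces NiCl2 to zerovalent nickel, which inserts into the C5–I bond; transmetalation gives a trivalent alkenylchromium species that adds to the C6 aldehyde with retention of the C4=C5 geometry. The closest known reaction type is the intramolecular Nozaki–Hiyama–Kishi alkenyl iodide–aldehyde coupling to medium and large rings, followed by lactonisation of the γ-alkoxy ester. The carbocycle closes by 10-exo-trig addition of C5 to C6, and the chromium alkoxide of 24 then closes the γ-lactone by 5-exo-trig acyl substitution at C12 with loss of methoxide, in the flask or on work-up. The new stereocenter C6 is controlled by C7 and C8: because they are anti, Felkin–Anh 1,2-induction (C8 branch anti to the nucleophile) and 1,3-induction from the β-silyloxy group select the same aldehyde face, the one that places H6 trans to H7. The step needs aldehyde-over-ester chemoselectivity, which alkenylchromium reagents provide, and ring closure over oligomerisation, which high dilution and the two preformed ring-cis alkenes favour. The silyl and PMB ethers are inert.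

Step 16
Reactants: 25 (6α,7αH,8β)-14-[(4-methoxybenzyl)oxy]-15-[(tert-butyldiphenylsilyl)oxy]-8-[(triethylsilyl)oxy]germacra-1(10),4-dien-12,6-olide
Product: 26 13-(dimethylamino) derivative of 25 (C11 epimers)
Conditions: LiN(i-Pr)2, THF, −78 °C; CH2=NMe2 iodide, −78 °C to rt
Reagents that add atoms: N,N-dimethylmethyleneiminium iodide, C=[N+](C)C.[I-]
Why: Mannich reaction of the lactone lithium enolate; C11 is the only acidic position and the C8 silyloxy group is not β to the enolate, so no elimination is expected, and the C11 configuration is irrelevant.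

Step 17
Reactants: 26 13-(dimethylamino) derivative of 25
Product: 28 (6α,7αH,8β)-14-[(4-methoxybenzyl)oxy]-15-[(tert-butyldiphenylsilyl)oxy]-8-[(triethylsilyl)oxy]germacra-1(10),4,11(13)-trien-12,6-olide, via trimethylammonium iodide 27 (not isolated)
Conditions: MeI, THF, rt; then aq. NaHCO3, EtOAc, rt
Reagents that add atoms: none
Why: Exhaustive methylation gives the quaternary ammonium salt, and mild base brings about Hofmann-type elimination of trimethylamine to the exocyclic C11=C13 methylene.

Step 18
Reactants: 28 (6α,7αH,8β)-14-[(4-methoxybenzyl)oxy]-15-[(tert-butyldiphenylsilyl)oxy]-8-[(triethylsilyl)oxy]germacra-1(10),4,11(13)-trien-12,6-olide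
Product: 29 (6α,7αH,8β)-8-hydroxy-14-[(4-methoxybenzyl)oxy]-15-[(tert-butyldiphenylsilyl)oxy]germacra-1(10),4,11(13)-trien-12,6-olide
Conditions: pyridinium p-toluenesulfonate, MeOH–CH2Cl2, 0 °C
Reagents that add atoms: none
Why: A secondary TES ether is cleaved by acid-catalysed methanolysis while the primary TBDPS ether, the PMB ether and the lactone survive; acid avoids alkoxide-mediated translactonisation to O8 and conjugate addition to the methylene lactone.

Step 19
Reactants: 29 (6α,7αH,8β)-8-hydroxy-14-[(4-methoxybenzyl)oxy]-15-[(tert-butyldiphenylsilyl)oxy]germacra-1(10),4,11(13)-trien-12,6-olide; 30 (S)-2-methylbutanoic acid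
Product: 31 (6α,7αH,8β)-14-[(4-methoxybenzyl)oxy]-8-{[(2S)-2-methylbutanoyl]oxy}-15-[(tert-butyldiphenylsilyl)oxy]germacra-1(10),4,11(13)-trien-12,6-olide
Conditions: dicyclohexylcarbodiimide, 4-(dimethylamino)pyridine (cat.), CH2Cl2, 0 °C to rt
Reagents that add atoms: none
Why: Steglich esterification of the C8 alcohol with retention at C8; the acid's α-center bears no activating group and should not epimerise under these conditions.

Step 20
Reactants: 31 (6α,7αH,8β)-14-[(4-methoxybenzyl)oxy]-8-{[(2S)-2-methylbutanoyl]oxy}-15-[(tert-butyldiphenylsilyl)oxy]germacra-1(10),4,11(13)-trien-12,6-olide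
Product: 32 (6α,7αH,8β)-14-hydroxy-8-{[(2S)-2-methylbutanoyl]oxy}-15-[(tert-butyldiphenylsilyl)oxy]germacra-1(10),4,11(13)-trien-12,6-olide
Conditions: DDQ, CH2Cl2–pH 7 buffer, 0 °C
Reagents that add atoms: none
Why: Oxidative cleavage of the PMB ether (benzylic hydride abstraction, then hydrolysis of the oxocarbenium ion); the silyl ether, the esters and the alkenes are inert.

Step 21
Reactants: 32 (6α,7αH,8β)-14-hydroxy-8-{[(2S)-2-methylbutanoyl]oxy}-15-[(tert-butyldiphenylsilyl)oxy]germacra-1(10),4,11(13)-trien-12,6-olide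
Product: 33 (6α,7αH,8β)-8-{[(2S)-2-methylbutanoyl]oxy}-14-oxo-15-[(tert-butyldiphenylsilyl)oxy]germacra-1(10),4,11(13)-trien-12,6-olide
Conditions: MnO2, CH2Cl2, rt
Reagents that add atoms: none
Why: MnO2 oxidises the primary allylic alcohol to the enal under neutral conditions; the arrangement with C2 trans to the formyl group is also the more stable enal geometry, so no isomerisation is expected.

Step 22
Reactants: 33 (6α,7αH,8β)-8-{[(2S)-2-methylbutanoyl]oxy}-14-oxo-15-[(tert-butyldiphenylsilyl)oxy]germacra-1(10),4,11(13)-trien-12,6-olide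
Product: 34 (6R,7R,8R)-15-hydroxy-8-{[(2S)-2-methylbutanoyl]oxy}-14-oxogermacra-1(10),4,11(13)-trien-12,6-olide (target CNP0168859.6)
Conditions: HF·pyridine, pyridine, THF, 0 °C to rt
Reagents that add atoms: none
Why: Buffered HF·pyridine removes the silyl ether under mildly acidic conditions that spare the enal, the methylene lactone and the ester, all of which would suffer under basic fluoride.

## Compound list

1 | prop-2-yn-1-ol (propargyl alcohol) | C#CCO | starting material
2 | tert-butyl(diphenyl)(prop-2-yn-1-yloxy)silane | C#CCO[Si](c1ccccc1)(c1ccccc1)C(C)(C)C | intermediate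
3 | 2-(2-bromoethyl)-1,3-dioxolane | BrCCC1OCCO1 | starting material
4 | [2-(1,3-dioxolan-2-yl)ethyl]magnesium bromide (not isolated) | Br[Mg]CCC1OCCO1 | intermediate
5 | [2-(1,3-dioxolan-2-yl)ethyl]copper, as its MgBr2 complex (not isolated) | [Cu]CCC1OCCO1 | intermediate
6 | (E)-{2-{[(tert-butyldiphenylsilyl)oxy]methyl}-4-(1,3-dioxolan-2-yl)but-1-en-1-yl}copper (not isolated) | [Cu]/C=C(/CO[Si](c1ccccc1)(c1ccccc1)C(C)(C)C)CCC1OCCO1 | intermediate
7 | (E)-tert-butyl{[4-(1,3-dioxolan-2-yl)-2-(iodomethylidene)butyl]oxy}diphenylsilane | I/C=C(/CO[Si](c1ccccc1)(c1ccccc1)C(C)(C)C)CCC1OCCO1 | intermediate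
8 | (E)-4-{[(tert-butyldiphenylsilyl)oxy]methyl}-5-iodopent-4-enal | I/C=C(/CO[Si](c1ccccc1)(c1ccccc1)C(C)(C)C)CCC=O | intermediate
9 | triethyl phosphonoacetate | CCOC(=O)CP(=O)(OCC)OCC | starting material
10 | (2-bromoethoxy)(tert-butyl)dimethylsilane | BrCCO[Si](C)(C)C(C)(C)C | starting material
11 | ethyl 4-[(tert-butyldimethylsilyl)oxy]-2-(diethoxyphosphoryl)butanoate (racemic) | CCOC(=O)C(CCO[Si](C)(C)C(C)(C)C)P(=O)(OCC)OCC | intermediate
12 | ethyl (2E,6E)-2-{2-[(tert-butyldimethylsilyl)oxy]ethyl}-6-{[(tert-butyldiphenylsilyl)oxy]methyl}-7-iodohepta-2,6-dienoate | I/C=C(/CO[Si](c1ccccc1)(c1ccccc1)C(C)(C)C)CC/C=C(/C(=O)OCC)CCO[Si](C)(C)C(C)(C)C | intermediate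
13 | (2E,6E)-2-{2-[(tert-butyldimethylsilyl)oxy]ethyl}-6-{[(tert-butyldiphenylsilyl)oxy]methyl}-7-iodohepta-2,6-dien-1-ol | I/C=C(/CO[Si](c1ccccc1)(c1ccccc1)C(C)(C)C)CC/C=C(/CO)CCO[Si](C)(C)C(C)(C)C | intermediate
14 | tert-butyl{[(3E,7E)-8-iodo-3-{[(4-methoxybenzyl)oxy]methyl}-7-{[(tert-butyldiphenylsilyl)oxy]methyl}octa-3,7-dien-1-yl]oxy}dimethylsilane | I/C=C(/CO[Si](c1ccccc1)(c1ccccc1)C(C)(C)C)CC/C=C(/COCc1ccc(OC)cc1)CCO[Si](C)(C)C(C)(C)C | intermediate
15 | (3E,7E)-8-iodo-3-{[(4-methoxybenzyl)oxy]methyl}-7-{[(tert-butyldiphenylsilyl)oxy]methyl}octa-3,7-dien-1-ol | I/C=C(/CO[Si](c1ccccc1)(c1ccccc1)C(C)(C)C)CC/C=C(/COCc1ccc(OC)cc1)CCO | intermediate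
16 | (3E,7E)-8-iodo-3-{[(4-methoxybenzyl)oxy]methyl}-7-{[(tert-butyldiphenylsilyl)oxy]methyl}octa-3,7-dienal | I/C=C(/CO[Si](c1ccccc1)(c1ccccc1)C(C)(C)C)CC/C=C(/COCc1ccc(OC)cc1)CC=O | intermediate
17 | (S)-4-benzyl-1,3-oxazolidin-2-one | O=C1N[C@@H](Cc2ccccc2)CO1 | starting material
18 | methyl 4-chloro-4-oxobutanoate | COC(=O)CCC(Cl)=O | starting material
19 | methyl 4-[(4S)-4-benzyl-2-oxo-1,3-oxazolidin-3-yl]-4-oxobutanoate | COC(=O)CCC(=O)N1C(=O)OC[C@@H]1Cc1ccccc1 | intermediate
20 | methyl (3R,4R,6E,10E)-3-{[(4S)-4-benzyl-2-oxo-1,3-oxazolidin-3-yl]carbonyl}-4-hydroxy-11-iodo-6-{[(4-methoxybenzyl)oxy]methyl}-10-{[(tert-butyldiphenylsilyl)oxy]methyl}undeca-6,10-dienoate | I/C=C(/CO[Si](c1ccccc1)(c1ccccc1)C(C)(C)C)CC/C=C(/COCc1ccc(OC)cc1)C[C@@H](O)[C@H](C(=O)N1C(=O)OC[C@@H]1Cc1ccccc1)CC(=O)OC | intermediate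
21 | 4-O-triethylsilyl ether of 20 | I/C=C(/CO[Si](c1ccccc1)(c1ccccc1)C(C)(C)C)CC/C=C(/COCc1ccc(OC)cc1)C[C@@H](O[Si](CC)(CC)CC)[C@H](C(=O)N1C(=O)OC[C@@H]1Cc1ccccc1)CC(=O)OC | intermediate
22 | methyl (3R,4R,6E,10E)-3-[(ethylsulfanyl)carbonyl]-11-iodo-6-{[(4-methoxybenzyl)oxy]methyl}-10-{[(tert-butyldiphenylsilyl)oxy]methyl}-4-[(triethylsilyl)oxy]undeca-6,10-dienoate | I/C=C(/CO[Si](c1ccccc1)(c1ccccc1)C(C)(C)C)CC/C=C(/COCc1ccc(OC)cc1)C[C@@H](O[Si](CC)(CC)CC)[C@H](C(=O)SCC)CC(=O)OC | intermediate
23 | methyl (3R,4R,6E,10E)-3-formyl-11-iodo-6-{[(4-methoxybenzyl)oxy]methyl}-10-{[(tert-butyldiphenylsilyl)oxy]methyl}-4-[(triethylsilyl)oxy]undeca-6,10-dienoate (C5 alkenyl iodide, C6 aldehyde, C12 methyl ester) | I/C=C(/CO[Si](c1ccccc1)(c1ccccc1)C(C)(C)C)CC/C=C(/COCc1ccc(OC)cc1)C[C@@H](O[Si](CC)(CC)CC)[C@H](C=O)CC(=O)OC | intermediate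
24 | ten-membered hydroxy ester: methyl ester of the 12,6-seco acid of 25 with 6α-OH, formed as its chromium alkoxide (not isolated) | COC(=O)C[C@H]1[C@H](O)/C=C(/CO[Si](c2ccccc2)(c2ccccc2)C(C)(C)C)CC/C=C(/COCc2ccc(OC)cc2)C[C@H]1O[Si](CC)(CC)CC | intermediate
25 | (6α,7αH,8β)-14-[(4-methoxybenzyl)oxy]-15-[(tert-butyldiphenylsilyl)oxy]-8-[(triethylsilyl)oxy]germacra-1(10),4-dien-12,6-olide, ring alkenes ring-cis, lactone trans-fused | C1C(=O)O[C@@H]2/C=C(/CO[Si](c3ccccc3)(c3ccccc3)C(C)(C)C)CC/C=C(/COCc3ccc(OC)cc3)C[C@@H](O[Si](CC)(CC)CC)[C@@H]12 | intermediate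
26 | 13-(dimethylamino) derivative of 25 (C11 epimers) | CN(C)CC1C(=O)O[C@@H]2/C=C(/CO[Si](c3ccccc3)(c3ccccc3)C(C)(C)C)CC/C=C(/COCc3ccc(OC)cc3)C[C@@H](O[Si](CC)(CC)CC)[C@@H]12 | intermediate
27 | 13-(trimethylammonio) iodide of 25 (C11 epimers, not isolated) | C[N+](C)(C)CC1C(=O)O[C@@H]2/C=C(/CO[Si](c3ccccc3)(c3ccccc3)C(C)(C)C)CC/C=C(/COCc3ccc(OC)cc3)C[C@@H](O[Si](CC)(CC)CC)[C@@H]12.[I-] | intermediate
28 | (6α,7αH,8β)-14-[(4-methoxybenzyl)oxy]-15-[(tert-butyldiphenylsilyl)oxy]-8-[(triethylsilyl)oxy]germacra-1(10),4,11(13)-trien-12,6-olide | C=C1C(=O)O[C@@H]2/C=C(/CO[Si](c3ccccc3)(c3ccccc3)C(C)(C)C)CC/C=C(/COCc3ccc(OC)cc3)C[C@@H](O[Si](CC)(CC)CC)[C@@H]12 | intermediate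
29 | (6α,7αH,8β)-8-hydroxy-14-[(4-methoxybenzyl)oxy]-15-[(tert-butyldiphenylsilyl)oxy]germacra-1(10),4,11(13)-trien-12,6-olide | C=C1C(=O)O[C@@H]2/C=C(/CO[Si](c3ccccc3)(c3ccccc3)C(C)(C)C)CC/C=C(/COCc3ccc(OC)cc3)C[C@@H](O)[C@@H]12 | intermediate
30 | (S)-2-methylbutanoic acid | CC[C@H](C)C(=O)O | starting material
31 | (6α,7αH,8β)-14-[(4-methoxybenzyl)oxy]-8-{[(2S)-2-methylbutanoyl]oxy}-15-[(tert-butyldiphenylsilyl)oxy]germacra-1(10),4,11(13)-trien-12,6-olide | C=C1C(=O)O[C@@H]2/C=C(/CO[Si](c3ccccc3)(c3ccccc3)C(C)(C)C)CC/C=C(/COCc3ccc(OC)cc3)C[C@@H](OC(=O)[C@@H](C)CC)[C@@H]12 | intermediate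
32 | (6α,7αH,8β)-14-hydroxy-8-{[(2S)-2-methylbutanoyl]oxy}-15-[(tert-butyldiphenylsilyl)oxy]germacra-1(10),4,11(13)-trien-12,6-olide | C=C1C(=O)O[C@@H]2/C=C(/CO[Si](c3ccccc3)(c3ccccc3)C(C)(C)C)CC/C=C(/CO)C[C@@H](OC(=O)[C@@H](C)CC)[C@@H]12 | intermediate
33 | (6α,7αH,8β)-8-{[(2S)-2-methylbutanoyl]oxy}-14-oxo-15-[(tert-butyldiphenylsilyl)oxy]germacra-1(10),4,11(13)-trien-12,6-olide | C=C1C(=O)O[C@@H]2/C=C(/CO[Si](c3ccccc3)(c3ccccc3)C(C)(C)C)CC/C=C(/C=O)C[C@@H](OC(=O)[C@@H](C)CC)[C@@H]12 | intermediate
34 | (6R,7R,8R)-15-hydroxy-8-{[(2S)-2-methylbutanoyl]oxy}-14-oxogermacra-1(10),4,11(13)-trien-12,6-olide (CNP0168859.6) | C=C1C(=O)O[C@@H]2/C=C(/CO)CC/C=C(/C=O)C[C@@H](OC(=O)[C@@H](C)CC)[C@@H]12 | target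

## Step count and risks

Total: 22 steps. Longest linear sequence: 20 steps, from 1 through 2, 7, 8, 12, 13, 14, 15, 16, 20, 21, 22, 23, 25, 26, 28, 29, 31, 32 and 33 to 34 (steps 1–3, 5–9 and 11–22).

**Step 15 (key step).** The most likely failure is poor facial selectivity at C6: the ten-membered transition state may not be able to adopt the Felkin–Anh arrangement that the open-chain bias prefers. Intermolecular coupling or simple reduction of the C–I bond may also compete at the dilution needed. Fallback: from 23 the coupling is run as before; if the wrong face is attacked, the product is the C6-epimeric hydroxy ester F1 (or its cis-fused lactone). Saponification with LiOH gives the C6-epimeric seco acid F2, and Mitsunobu lactonisation (PPh3, diisopropyl azodicarboxylate) closes the lactone by SN2 displacement at C6 with inversion instead of acyl substitution with retention, returning to 25.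

**Step 11.** Anti selectivity may erode because 16 is α-unbranched, the Lewis acid may move the β,γ double bond of 16 into conjugation, and the adduct may lactonise onto C12 before silylation. Fallback: a reagent-controlled anti aldol on a thioester, starting from 18 and 16 and returning at 23. Compound 18 and 2-methylpropane-2-thiol (pyridine) give S-tert-butyl 4-methoxy-4-oxobutanethioate F3, which is enolised at the thioester only. Its E enol borinate, made with a menthone-derived bis(2-isopropyl-5-methylcyclohexylmethyl)boron bromide of the appropriate handedness and Et3N, adds to 16 through a closed chair transition state with no Lewis acid on the aldehyde, giving anti β-hydroxy thioester F4. Silylation (Et3SiOTf, 2,6-lutidine) gives silyl ether F5, and i-Bu2AlH at −78 °C reduces the thioester to 23.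

**Step 2.** Addition may occur with reversed regiochemistry (copper on C4, β to oxygen), followed by β-elimination to an allene, and carbometalation by a functionalised alkylcopper in THF may be incomplete. Fallback: the geometry is built by a different syn addition, from 2 back to 8. Pd(PPh3)4-catalysed cis addition of Me3Si–SnBu3 to 2 places tin on C4 and silicon on C5, giving (Z)-silyl stannyl alkene F6. Stille coupling of the alkenylstannane with allyl bromide gives allyl vinylsilane F7. 9-BBN, then NaOH and H2O2, hydroborates only the terminal alkene to give alcohol F8. N-Iodosuccinimide replaces silicon by iodine with retention to give iodo alcohol F9, and Dess–Martin oxidation gives 8.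

**Step 5.** E selectivity in forming the trisubstituted enoate may be incomplete; the minor isomer would carry C2 and C9 trans into the ring and may be hard to separate. Fallback: from 8 back to 13 through a cyclic stabilised ylide. Wittig reaction of 8 with commercial 3-(triphenylphosphoranylidene)dihydrofuran-2(3H)-one gives (E)-alkylidene lactone F10. Opening with MeNH(OMe)·HCl and i-PrMgCl gives hydroxy Weinreb amide F11, and t-BuMe2SiCl with imidazole gives silyl ether F12. i-Bu2AlH at −78 °C gives enal F13, and Luche reduction (NaBH4, CeCl3) gives 13.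

## Further compounds

F1 | step 15 | C6 epimer of hydroxy ester 24 (6β-OH) | COC(=O)C[C@H]1[C@@H](O)/C=C(/CO[Si](c2ccccc2)(c2ccccc2)C(C)(C)C)CC/C=C(/COCc2ccc(OC)cc2)C[C@H]1O[Si](CC)(CC)CC
F2 | step 15 | C6-epimeric seco acid (carboxylic acid of F1) | OC(=O)C[C@H]1[C@@H](O)/C=C(/CO[Si](c2ccccc2)(c2ccccc2)C(C)(C)C)CC/C=C(/COCc2ccc(OC)cc2)C[C@H]1O[Si](CC)(CC)CC
F3 | step 11 | S-tert-butyl 4-methoxy-4-oxobutanethioate | COC(=O)CCC(=O)SC(C)(C)C
F4 | step 11 | methyl (3R,4R,6E,10E)-3-[(tert-butylsulfanyl)carbonyl]-4-hydroxy-11-iodo-6-{[(4-methoxybenzyl)oxy]methyl}-10-{[(tert-butyldiphenylsilyl)oxy]methyl}undeca-6,10-dienoate | I/C=C(/CO[Si](c1ccccc1)(c1ccccc1)C(C)(C)C)CC/C=C(/COCc1ccc(OC)cc1)C[C@@H](O)[C@H](C(=O)SC(C)(C)C)CC(=O)OC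
F5 | step 11 | 4-O-triethylsilyl ether of F4 | I/C=C(/CO[Si](c1ccccc1)(c1ccccc1)C(C)(C)C)CC/C=C(/COCc1ccc(OC)cc1)C[C@@H](O[Si](CC)(CC)CC)[C@H](C(=O)SC(C)(C)C)CC(=O)OC
F6 | step 2 | (Z)-tert-butyldiphenyl{[2-(tributylstannyl)-3-(trimethylsilyl)prop-2-en-1-yl]oxy}silane | C[Si](C)(C)/C=C(\[Sn](CCCC)(CCCC)CCCC)CO[Si](c1ccccc1)(c1ccccc1)C(C)(C)C
F7 | step 2 | (E)-tert-butyldiphenyl({2-[(trimethylsilyl)methylidene]pent-4-en-1-yl}oxy)silane | C[Si](C)(C)/C=C(\CC=C)CO[Si](c1ccccc1)(c1ccccc1)C(C)(C)C
F8 | step 2 | (E)-5-[(tert-butyldiphenylsilyl)oxy]-4-[(trimethylsilyl)methylidene]pentan-1-ol | C[Si](C)(C)/C=C(\CCCO)CO[Si](c1ccccc1)(c1ccccc1)C(C)(C)C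
F9 | step 2 | (E)-4-{[(tert-butyldiphenylsilyl)oxy]methyl}-5-iodopent-4-en-1-ol | I/C=C(\CCCO)CO[Si](c1ccccc1)(c1ccccc1)C(C)(C)C
F10 | step 5 | (3E)-3-[(4E)-4-{[(tert-butyldiphenylsilyl)oxy]methyl}-5-iodopent-4-en-1-ylidene]dihydrofuran-2(3H)-one | I/C=C(/CO[Si](c1ccccc1)(c1ccccc1)C(C)(C)C)CC/C=C1\CCOC1=O
F11 | step 5 | (2E,6E)-2-(2-hydroxyethyl)-7-iodo-N-methoxy-N-methyl-6-{[(tert-butyldiphenylsilyl)oxy]methyl}hepta-2,6-dienamide | I/C=C(/CO[Si](c1ccccc1)(c1ccccc1)C(C)(C)C)CC/C=C(/C(=O)N(C)OC)CCO
F12 | step 5 | O-tert-butyldimethylsilyl ether of F11 | I/C=C(/CO[Si](c1ccccc1)(c1ccccc1)C(C)(C)C)CC/C=C(/C(=O)N(C)OC)CCO[Si](C)(C)C(C)(C)C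
F13 | step 5 | (2E,6E)-2-{2-[(tert-butyldimethylsilyl)oxy]ethyl}-6-{[(tert-butyldiphenylsilyl)oxy]methyl}-7-iodohepta-2,6-dienal | I/C=C(/CO[Si](c1ccccc1)(c1ccccc1)C(C)(C)C)CC/C=C(/C=O)CCO[Si](C)(C)C(C)(C)C
A1 | alternative 1 | cyclodecadienal with ring-cis C4=C5 and ring-trans C1=C10, O6-TBS, O8-PMB, isopropenyl-type C7 side chain | CC(C)(C)[Si](C)(C)O[C@@H]1/C=C(/CO[Si](c2ccccc2)(c2ccccc2)C(C)(C)C)CC/C=C(\C=O)C[C@@H](OCc2ccc(OC)cc2)[C@H]1C(=C)CO[Si](C)(C)C(C)(C)C
A2 | alternative 2 | trans-fused ten-membered γ-lactone with C14 methyl ester, O8-TBS, O15-TBDPS | C1C(=O)O[C@@H]2/C=C(/CO[Si](c3ccccc3)(c3ccccc3)C(C)(C)C)CC/C=C(/C(=O)OC)C[C@@H](O[Si](C)(C)C(C)(C)C)[C@@H]12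
A3 | alternative 3 | 8-hydroxy germacranolide with O14-PMB and O15-TBDPS (identical with 29) | C=C1C(=O)O[C@@H]2/C=C(/CO[Si](c3ccccc3)(c3ccccc3)C(C)(C)C)CC/C=C(/COCc3ccc(OC)cc3)C[C@@H](O)[C@@H]12
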